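**Retrosynthetic overview**

1. Tetralin numbering is used: C1 carries the pendant (primed) aryl ring, C2 and C3 carry the hydroxymethyl groups, C4 is the methylene, ring A is C4a–C8a, ring B is C1–C4/C4a/C8a. Target 19 comes from its bis(benzyl ether) 18 by hydrogenolysis.
2. Key disconnection: C1–C1′ together with C1–C8a. Compound 18 arises in one operation from cyclic acetal 13 and potassium aryltrifluoroborate 15, by aryl transfer to C1 followed by Lewis-acid closure of ring B.
3. Enabling feature: C1 is doubly benzylic, between C1′ (para to the C4′ oxygen) and C8a (ortho to the C8 methoxy and para to the C6 methoxy group), and the oxygen of the C3 hydroxymethyl group lies four bonds from C1. C1 can therefore be held at the aldehyde level as a five-membered cyclic acetal (a temporary ring) that gives this oxygen back when ring B closes; ring A stems from a symmetrical 4-oxy-3,5-dimethoxybenzyl unit, so its two ortho positions are equivalent.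
4. Acetal 13 comes from trans-lactone 11 by reduction and ring switch (lactone to tetrahydrofuran); 11 from lactone 9 by anti α-(dimethoxymethyl)ation (C2 relayed from C3); 9 from (S)-epichlorohydrin 3 (C3 bought), dimethyl malonate 4 and aryl bromide 2 through cyclopropane lactone 6.
5. Ring order: ring A and the pendant ring are bought; temporary cyclopropane and lactone (steps 2–4), temporary tetrahydrofuran (step 6), ring B last (step 8).

Key step: step 8

Remark: compounds 1, 3, 4 and 14 are taken as commercially available; both phenols are carried as benzyl ethers so that one hydrogenolysis ends the route.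

**Route**

Step 1
Reactants: 1 4-bromo-2,6-dimethoxyphenol
Product: 2 2-(benzyloxy)-5-bromo-1,3-dimethoxybenzene
Conditions: BnBr, K2CO3, DMF, rt
Reagents that add atoms: benzyl bromide, BrCc1ccccc1
Why: Williamson ether synthesis on the phenoxide gives a benzyl ether that should survive the Grignard, hydride and Lewis-acid steps and fall off by hydrogenolysis at the end.

Step 2
Reactants: 3 (S)-epichlorohydrin; 4 dimethyl malonate
Product: 6 methyl (1R,5S)-2-oxo-3-oxabicyclo[3.1.0]hexane-1-carboxylate, via epoxymalonate 5 (not isolated)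
Conditions: NaOMe, MeOH, rt → reflux
Reagents that add atoms: none
Why: In a known double-alkylation cascade the malonate anion opens the epoxide at its CH2 end, the alkoxide displaces chloride to give epoxide 5, the malonate carbanion opens 5 at the stereocentre in a 3-exo-tet SN2 closure with inversion and the freed alkoxide lactonises, so that C5 derives from the bought stereocentre and C1 follows from the cis ring fusion.

Step 3
Reactants: 2 2-(benzyloxy)-5-bromo-1,3-dimethoxybenzene; 6 methyl (1R,5S)-2-oxo-3-oxabicyclo[3.1.0]hexane-1-carboxylate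
Product: 8 methyl (3R,4S)-4-{[4-(benzyloxy)-3,5-dimethoxyphenyl]methyl}-2-oxooxolane-3-carboxylate, via arylmagnesium bromide 7 (not isolated)
Conditions: Mg, THF, reflux; then 6, CuI (cat.), THF, −30 → 0 °C
Reagents that add atoms: none
Why: Copper-catalysed homoconjugate addition of the aryl Grignard reagent should open the doubly activated cyclopropane at its CH2 carbon and give the malonate-type enolate without touching the stereocentre, a known reaction type for this bicyclic lactone.

Step 4
Reactants: 8 methyl (3R,4S)-4-{[4-(benzyloxy)-3,5-dimethoxyphenyl]methyl}-2-oxooxolane-3-carboxylate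
Product: 9 (4S)-4-{[4-(benzyloxy)-3,5-dimethoxyphenyl]methyl}oxolan-2-one
Conditions: LiCl, H2O, DMSO, 140 °C
Reagents that add atoms: none
Why: Krapcho dealkoxycarbonylation (demethylation by chloride, loss of CO2, protonation) should remove the extra ester and leave the β-stereocentre untouched.

Step 5
Reactants: 9 (4S)-4-{[4-(benzyloxy)-3,5-dimethoxyphenyl]methyl}oxolan-2-one
Product: 11 (3R,4S)-4-{[4-(benzyloxy)-3,5-dimethoxyphenyl]methyl}-3-(dimethoxymethyl)oxolan-2-one, via silyl ketene acetal 10 (not isolated)
Conditions: LDA, TMSCl, THF, −78 °C; then HC(OMe)3, TMSOTf (cat.), CH2Cl2, −78 °C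
Reagents that add atoms: trimethyl orthoformate, COC(OC)OC
Why: A Mukaiyama-type addition of the lactone silyl ketene acetal to the dimethoxycarbenium ion from the orthoester should install the masked formyl carbon (the future C1) at the α-carbon anti to the neighbouring arylmethyl group, which sets the future C2 centre in the trans (also thermodynamic) arrangement.

Step 6
Reactants: 11 (3R,4S)-4-{[4-(benzyloxy)-3,5-dimethoxyphenyl]methyl}-3-(dimethoxymethyl)oxolan-2-one
Product: 13 [(3S,4S)-4-{[4-(benzyloxy)-3,5-dimethoxyphenyl]methyl}-2-methoxyoxolan-3-yl]methanol (both C2 anomers), via diol acetal 12 (not isolated)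
Conditions: LiAlH4, THF, 0 °C; then PPTS (cat.), CH2Cl2, rt
Reagents that add atoms: none
Why: LiAlH4 should reduce the lactone to the diol without touching the acetal, and mild acid then exchanges the dimethyl acetal into the five-membered cyclic methyl acetal with the hydroxyl four bonds away, a ring switch that turns the trans-lactone into the 3,4-cis tetrahydrofuran needed for an all-trans tetralin and touches no stereocentre.

Step 7
Reactants: 14 [4-(benzyloxy)-3-methoxyphenyl]boronic acid
Product: 15 potassium [4-(benzyloxy)-3-methoxyphenyl]trifluoroborate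
Conditions: KHF2, MeOH–H2O, rt
Reagents that add atoms: potassium hydrogen difluoride, F.[F-].[K+]
Why: Standard conversion of an arylboronic acid into its potassium trifluoroborate salt, which precipitates and stores well.

Step 8
Reactants: 13 [(3S,4S)-4-{[4-(benzyloxy)-3,5-dimethoxyphenyl]methyl}-2-methoxyoxolan-3-yl]methanol; 15 potassium [4-(benzyloxy)-3-methoxyphenyl]trifluoroborate
Product: 18 [(1R,2S,3S)-7-(benzyloxy)-1-[4-(benzyloxy)-3-methoxyphenyl]-6,8-dimethoxy-1,2,3,4-tetrahydronaphthalene-2,3-diyl]dimethanol, via aryldifluoroborane 16 (not isolated), via 2-aryltetrahydrofuran 17 (not isolated)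
Conditions: BF3·OEt2, MeCN–CH2Cl2, −20 °C → rt
Reagents that add atoms: none
Why: BF3 strips fluoride from 15 to give aryldifluoroborane 16, which takes methoxide from acetal 13; the five-membered oxocarbenium ion then receives the aryl group from boron at the ipso carbon, so the C1–C1′ bond forms with the pendant-ring regiochemistry fixed by the C–B bond and gives 2-aryltetrahydrofuran 17. The same Lewis acid then ionises the benzylic C1–O bond of 17, the cation being stabilised by the para oxygen of the pendant ring, and ring A attacks it. Ring B closes by Friedel–Crafts alkylation, formally a 6-endo-trig attack of the C4a=C8a π bond on the planar C1 cation through a chair-like transition state, at a ring-A carbon that is ortho to one methoxy group and para to the other; the two ortho positions of the benzyl unit are equivalent, so no regiochemical choice arises. The closest known reaction types are the BF3-mediated coupling of potassium organotrifluoroborates with O,O-acetals and the acid-induced cycloalkylation of 2-aryl-3-(hydroxymethyl)-4-benzyltetrahydrofurans to 1-aryltetralins. C1 is the only new stereocentre and is set in the ring closure by C2 and C3, since the chair with the aryl group and both side chains pseudo-equatorial should give the 1,2-trans-2,3-trans product, while the configuration at the aryl-bearing carbon of 17 does not matter because that carbon becomes planar. The step needs aryl transfer to outrun loss of the C2 proton from the oxocarbenium ion and intramolecular capture of the cation to outrun intermolecular capture; the low starting temperature and the six-membered tether should secure both.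

Step 9
Reactants: 18 [(1R,2S,3S)-7-(benzyloxy)-1-[4-(benzyloxy)-3-methoxyphenyl]-6,8-dimethoxy-1,2,3,4-tetrahydronaphthalene-2,3-diyl]dimethanol
Product: 19 [(1R,2S,3S)-7-hydroxy-1-(4-hydroxy-3-methoxyphenyl)-6,8-dimethoxy-1,2,3,4-tetrahydronaphthalene-2,3-diyl]dimethanol
Conditions: H2 (1 atm), Pd/C, EtOAc–MeOH, rt
Reagents that add atoms: none
Why: Hydrogenolysis over Pd/C should cleave both aryl benzyl ethers and leave the tetralin, the methyl ethers, the primary alcohols and the three stereocentres untouched.

**Compound list**

1 | 4-bromo-2,6-dimethoxyphenol | COc1cc(Br)cc(OC)c1O | starting material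
2 | 2-(benzyloxy)-5-bromo-1,3-dimethoxybenzene | COc1cc(Br)cc(OC)c1OCc1ccccc1 | intermediate
3 | (S)-epichlorohydrin | ClC[C@@H]1CO1 | starting material
4 | dimethyl malonate | COC(=O)CC(=O)OC | starting material
5 | dimethyl 2-{[(2S)-oxiran-2-yl]methyl}propanedioate (epoxymalonate) | COC(=O)C(C[C@H]1CO1)C(=O)OC | intermediate
6 | methyl (1R,5S)-2-oxo-3-oxabicyclo[3.1.0]hexane-1-carboxylate | O=C1OC[C@H]2C[C@@]12C(=O)OC | intermediate
7 | [4-(benzyloxy)-3,5-dimethoxyphenyl]magnesium bromide | COc1cc([Mg]Br)cc(OC)c1OCc1ccccc1 | intermediate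
8 | methyl (3R,4S)-4-{[4-(benzyloxy)-3,5-dimethoxyphenyl]methyl}-2-oxooxolane-3-carboxylate (trans; C3 is labile and is lost in step 4) | COC(=O)[C@@H]1C(=O)OC[C@H]1Cc1cc(OC)c(OCc2ccccc2)c(OC)c1 | intermediate
9 | (4S)-4-{[4-(benzyloxy)-3,5-dimethoxyphenyl]methyl}oxolan-2-one | COc1cc(C[C@@H]2COC(=O)C2)cc(OC)c1OCc1ccccc1 | intermediate
10 | {[(4S)-4-{[4-(benzyloxy)-3,5-dimethoxyphenyl]methyl}-4,5-dihydrofuran-2-yl]oxy}trimethylsilane (silyl ketene acetal) | C[Si](C)(C)OC1=C[C@H](Cc2cc(OC)c(OCc3ccccc3)c(OC)c2)CO1 | intermediate
11 | (3R,4S)-4-{[4-(benzyloxy)-3,5-dimethoxyphenyl]methyl}-3-(dimethoxymethyl)oxolan-2-one (trans) | COC(OC)[C@@H]1C(=O)OC[C@H]1Cc1cc(OC)c(OCc2ccccc2)c(OC)c1 | intermediate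
12 | (2S,3S)-2-{[4-(benzyloxy)-3,5-dimethoxyphenyl]methyl}-3-(dimethoxymethyl)butane-1,4-diol (diol acetal) | COC(OC)[C@H](CO)[C@@H](CO)Cc1cc(OC)c(OCc2ccccc2)c(OC)c1 | intermediate
13 | [(3S,4S)-4-{[4-(benzyloxy)-3,5-dimethoxyphenyl]methyl}-2-methoxyoxolan-3-yl]methanol (3,4-cis; both C2 anomers) | COC1OC[C@@H](Cc2cc(OC)c(OCc3ccccc3)c(OC)c2)[C@H]1CO | intermediate
14 | [4-(benzyloxy)-3-methoxyphenyl]boronic acid | COc1cc(B(O)O)ccc1OCc1ccccc1 | starting material
15 | potassium [4-(benzyloxy)-3-methoxyphenyl]trifluoroborate | COc1cc([B-](F)(F)F)ccc1OCc1ccccc1.[K+] | intermediate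
16 | [4-(benzyloxy)-3-methoxyphenyl]difluoroborane | COc1cc(B(F)F)ccc1OCc1ccccc1 | intermediate
17 | [(3S,4S)-2-[4-(benzyloxy)-3-methoxyphenyl]-4-{[4-(benzyloxy)-3,5-dimethoxyphenyl]methyl}oxolan-3-yl]methanol (C2 epimers; this centre becomes planar) | OC[C@H]1C(c2ccc(OCc3ccccc3)c(OC)c2)OC[C@H]1Cc1cc(OC)c(OCc2ccccc2)c(OC)c1 | intermediate
18 | [(1R,2S,3S)-7-(benzyloxy)-1-[4-(benzyloxy)-3-methoxyphenyl]-6,8-dimethoxy-1,2,3,4-tetrahydronaphthalene-2,3-diyl]dimethanol | COc1cc([C@@H]2c3c(cc(OC)c(OCc4ccccc4)c3OC)C[C@H](CO)[C@H]2CO)ccc1OCc1ccccc1 | intermediate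
19 | [(1R,2S,3S)-7-hydroxy-1-(4-hydroxy-3-methoxyphenyl)-6,8-dimethoxy-1,2,3,4-tetrahydronaphthalene-2,3-diyl]dimethanol (aryl at C1 trans to CH2OH at C2; CH2OH groups at C2 and C3 trans) | COc1cc([C@@H]2c3c(cc(OC)c(O)c3OC)C[C@H](CO)[C@H]2CO)ccc1O | target

**Step count and risks**

Total steps: 9. Longest linear sequence: 7 steps (1 → 2 → 8 → 9 → 11 → 13 → 18 → 19, steps 1, 3, 4, 5, 6, 8, 9).

Steps most likely to fail:

1. Step 8. The aryl group may be lost by protodeboronation before it is transferred. The oxocarbenium ion may lose its C2 proton and scramble C2. Ring A may capture the oxocarbenium ion before the aryl group arrives. Facial selectivity at C1 in the ring closure may be poor, or ionisation of the benzylic ether may stall. Fallback, known chemistry, setting out from 13: aqueous acid (AcOH–H2O–THF) should hydrolyse the methyl acetal to the lactol (3S,4S)-4-{[4-(benzyloxy)-3,5-dimethoxyphenyl]methyl}-3-(hydroxymethyl)oxolan-2-ol F1. Addition of an excess of [4-(benzyloxy)-3-methoxyphenyl]magnesium bromide F2 (from commercial 1-(benzyloxy)-4-bromo-2-methoxybenzene and Mg in THF) to the open hydroxy-aldehyde form should give the triol (2S,3S)-2-{[4-(benzyloxy)-3,5-dimethoxyphenyl]methyl}-3-{[4-(benzyloxy)-3-methoxyphenyl](hydroxy)methyl}butane-1,4-diol F3 as a mixture of carbinol epimers. TFA in CH2Cl2 at 0 °C should then ionise the benzylic carbinol and close ring B in the same stereochemical sense. The route is rejoined at 18.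

2. Step 5. Methanol may be eliminated from 11 under the Lewis acid to give the methoxymethylene lactone, the enolate may be silylated on carbon, or the anti selectivity may be low. Fallback, setting out from 9: Claisen formylation (NaH, HCO2Et, THF) should give the hydroxymethylene lactone (4S)-4-{[4-(benzyloxy)-3,5-dimethoxyphenyl]methyl}-3-(hydroxymethylidene)oxolan-2-one F4. Acetalisation (HC(OMe)3, MeOH, TsOH cat.) should then give the dimethyl acetal under thermodynamic control, where the trans isomer is favoured. The route is rejoined at 11.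

3. Step 3. The Grignard reagent may attack the lactone or ester carbonyl instead of the cyclopropane, or magnesium insertion into the electron-rich bromide may be sluggish. Fallback, setting out from 2 and bypassing 6 and 8:
   - Bromine–lithium exchange (n-BuLi, THF, −78 °C) and formylation with DMF should give 4-(benzyloxy)-3,5-dimethoxybenzaldehyde F5.
   - Stobbe condensation with dimethyl succinate (NaOMe, MeOH, reflux) should give the half-ester (3E)-4-[4-(benzyloxy)-3,5-dimethoxyphenyl]-3-(methoxycarbonyl)but-3-enoic acid F6.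
   - Asymmetric hydrogenation ([Rh(cod)2]BF4, a chiral bisphosphine of the DuPhos type in the enantiomer that delivers the (S)-acid, H2, MeOH) should give (3S)-4-[4-(benzyloxy)-3,5-dimethoxyphenyl]-3-(methoxycarbonyl)butanoic acid F7.
   - Reduction of the ester in the carboxylate salt with Ca(BH4)2 (from CaCl2 and NaBH4, EtOH), followed by acid lactonisation, should give the lactone. The route is rejoined at 9.

**Further compounds**

F1 | step 8 | (3S,4S)-4-{[4-(benzyloxy)-3,5-dimethoxyphenyl]methyl}-3-(hydroxymethyl)oxolan-2-ol (both anomers) | OC1OC[C@@H](Cc2cc(OC)c(OCc3ccccc3)c(OC)c2)[C@H]1CO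
F2 | step 8 | [4-(benzyloxy)-3-methoxyphenyl]magnesium bromide | COc1cc([Mg]Br)ccc1OCc1ccccc1
F3 | step 8 | (2S,3S)-2-{[4-(benzyloxy)-3,5-dimethoxyphenyl]methyl}-3-{[4-(benzyloxy)-3-methoxyphenyl](hydroxy)methyl}butane-1,4-diol (carbinol epimers) | OC[C@@H](Cc1cc(OC)c(OCc2ccccc2)c(OC)c1)[C@@H](CO)C(O)c1ccc(OCc2ccccc2)c(OC)c1
F4 | step 5 | (4S)-4-{[4-(benzyloxy)-3,5-dimethoxyphenyl]methyl}-3-(hydroxymethylidene)oxolan-2-one (enol, geometry not fixed) | OC=C1C(=O)OC[C@H]1Cc1cc(OC)c(OCc2ccccc2)c(OC)c1
F5 | step 3 | 4-(benzyloxy)-3,5-dimethoxybenzaldehyde | COc1cc(C=O)cc(OC)c1OCc1ccccc1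
F6 | step 3 | (3E)-4-[4-(benzyloxy)-3,5-dimethoxyphenyl]-3-(methoxycarbonyl)but-3-enoic acid | COC(=O)/C(=C/c1cc(OC)c(OCc2ccccc2)c(OC)c1)CC(=O)O
F7 | step 3 | (3S)-4-[4-(benzyloxy)-3,5-dimethoxyphenyl]-3-(methoxycarbonyl)butanoic acid | COC(=O)[C@H](CC(=O)O)Cc1cc(OC)c(OCc2ccccc2)c(OC)c1
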